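The cyclopentane ring (C5–C6–C7–C8–C9, iridoid numbering) is disconnected at C5–C6 to a cyclopropane (C5, C8, C9) fused to a pyranone and bearing vinyl (C7=C6) and ester (C10) groups on C8. A thermal vinylcyclopropane–cyclopentene rearrangement enlarges this three-membered ring by two atoms in one operation and delivers the cis-fused cyclopenta[c]pyran with C7=C8 and C10 in place. It exploits the C4 carbonyl (later the enol ether carbon carrying C11) flanking C5, which weakens the C5–C8 bond, and the latent C7=C8 unsaturation behind the trans C7–O/C8–OH pair. The precursor arises by Michael-initiated ring closure on an enantioenriched Achmatowicz pyranone whose C1 acetal relays all ring stereochemistry.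

Key step: step 5

Numbering used throughout: C1 acetal carbon, O2, C3=C4 enol ether, C5 and C9 ring-fusion carbons, C6–C8 cyclopentane carbons, C10 on C8, C11 on C4; β is the face of H-5 and H-9.
Assumption: (R)-3-methylpentanoic acid (21), methyl (Z)-2-bromobut-2-enoate (5) and tert-butyl(4-ethynylphenoxy)dimethylsilane (14) are treated as purchasable.

Step 1
Reactants: 1 furfuryl alcohol
Product: 2 6-hydroxy-2H-pyran-3(6H)-one (racemic lactol)
Conditions: mCPBA (1.05 equiv), CH2Cl2, 0 °C
Reagents that add atoms: 3-chloroperoxybenzoic acid, OOC(=O)c1cccc(Cl)c1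
Why: Achmatowicz rearrangement, in which oxidation of the furan and lactol closure of the resulting hydroxy enedione give the pyranone, whose only stereocenter (C1) stays labile by ring–chain tautomerism.

Step 2
Reactants: 2 6-hydroxy-2H-pyran-3(6H)-one
Product: 3 (S)-6-(isobutyryloxy)-2H-pyran-3(6H)-one
Conditions: (S)-benzotetramisole (5 mol %), (i-PrCO)2O (1.2 equiv), CHCl3, 0 °C
Reagents that add atoms: isobutyric anhydride, CC(C)C(=O)OC(=O)C(C)C
Why: Dynamic kinetic resolution by isothiourea-catalysed acyl transfer, in which the lactol enantiomers interconvert while the acyl-isothiouronium ion acylates one of them faster, so the catalyst enantiomer is chosen to fix C1 as S.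

Step 3
Reactants: 3 (S)-6-(isobutyryloxy)-2H-pyran-3(6H)-one
Product: 4 (R)-6-[(4-methoxybenzyl)oxy]-2H-pyran-3(6H)-one
Conditions: Pd2(dba)3·CHCl3 (2.5 mol %), PPh3 (10 mol %), 4-methoxybenzyl alcohol (1.5 equiv), CH2Cl2, 0 °C
Reagents that add atoms: 4-methoxybenzyl alcohol, COc1ccc(CO)cc1
Why: Tsuji–Trost-type O-glycosylation, in which ionisation anti to the carboxylate and anti attack of the alcohol on the π-allyl palladium complex give net retention at C1 and replace the base-labile ester by a robust acetal.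

Step 4
Reactants: 4 (R)-6-[(4-methoxybenzyl)oxy]-2H-pyran-3(6H)-one; 5 methyl (Z)-2-bromobut-2-enoate
Product: 8 methyl (1S,2R,6R)-2-[(4-methoxybenzyl)oxy]-5-oxo-7-vinyl-3-oxabicyclo[4.1.0]heptane-7-carboxylate (both epimers at the vinyl-bearing carbon C8), via lithium dienolate 6 (not isolated), via Michael adduct enolate 7 (not isolated)
Conditions: LiN(iPr)2 (1.1 equiv), THF–DMPU, −78 °C, 5; then 4, −78 → −20 °C
Reagents that add atoms: none
Why: Michael-initiated ring closure, in which the α-carbon of the bromodienolate adds to C9 anti to the C1 alkoxy group and the resulting C5 enolate displaces bromide (3-exo-tet), setting C9 and C5 as a cis-fused cyclopropane on the α face while C8 forms as a mixture that converges in step 5.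

Step 5
Reactants: 8 methyl (1S,2R,6R)-2-[(4-methoxybenzyl)oxy]-5-oxo-7-vinyl-3-oxabicyclo[4.1.0]heptane-7-carboxylate
Product: 9 methyl (1R,4aS,7aS)-1-[(4-methoxybenzyl)oxy]-4-oxo-1,3,4,4a,5,7a-hexahydrocyclopenta[c]pyran-7-carboxylate
Conditions: flash vacuum pyrolysis, 540 °C, 10⁻⁴ mbar, quartz tube conditioned with PbCO3
Reagents that add atoms: none
Why: Homolysis of the doubly activated C5–C8 cyclopropane bond should give a 1,3-diradical (α-keto radical at C5, ester-substituted allyl radical C8–C7–C6) that recombines at C5–C6, a formal 1,3-shift. The closest known reaction type is the vinylcyclopropane–cyclopentene rearrangement of 1-vinyl-1-alkoxycarbonyl bicyclic cyclopropyl ketones. The ring C5–C6–C7–C8–C9 closes by radical recombination at the terminus of the allyl unit, so the three-membered ring grows by the two vinyl carbons. C9 is untouched, and the re-formed C5 stereocenter is controlled by the C8–C7–C6 tether, which can reach C5 only from the α face where C8 is held, so the fusion is cis with H-5 and H-9 β and anti to the C1 oxygen. C8 becomes sp2, so both epimers of 8 give one product. The step needs cleavage of C5–C8 rather than C9–C8, which the C4 carbonyl secures by stabilising the C5 radical, and a short contact time to outrun the homodienyl 1,5-hydrogen shift of the endo-vinyl epimer.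

Step 6
Reactants: 9 methyl (1R,4aS,7aS)-1-[(4-methoxybenzyl)oxy]-4-oxo-1,3,4,4a,5,7a-hexahydrocyclopenta[c]pyran-7-carboxylate
Product: 11 methyl (1R,4aS,7aS)-1-[(4-methoxybenzyl)oxy]-4-{[(trifluoromethyl)sulfonyl]oxy}-1,4a,5,7a-tetrahydrocyclopenta[c]pyran-7-carboxylate, via potassium enolate 10 (not isolated)
Conditions: KN(SiMe3)2 (1.1 equiv), THF, −78 °C; then PhNTf2 (1.2 equiv), −78 → −40 °C
Reagents that add atoms: N-phenylbis(trifluoromethanesulfonimide), O=S(=O)(N(c1ccccc1)S(=O)(=O)C(F)(F)F)C(F)(F)F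
Why: Kinetic deprotonation at the less hindered C3 methylene and O-sulfonylation of the enolate give the C3=C4 enol triflate, the handle for C11.

Step 7
Reactants: 11 methyl (1R,4aS,7aS)-1-[(4-methoxybenzyl)oxy]-4-{[(trifluoromethyl)sulfonyl]oxy}-1,4a,5,7a-tetrahydrocyclopenta[c]pyran-7-carboxylate
Product: 12 (1R,4aS,7aS)-7-(hydroxymethyl)-1-[(4-methoxybenzyl)oxy]-1,4a,5,7a-tetrahydrocyclopenta[c]pyran-4-yl trifluoromethanesulfonate
Conditions: i-Bu2AlH (2.5 equiv), CH2Cl2, −78 °C; aqueous KNaC4H4O6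
Reagents that add atoms: none
Why: 1,2-Reduction of the conjugated ester by the aluminium hydride should stop at the allylic alcohol, and the vinyl triflate and the acetal are inert at −78 °C.

Step 8
Reactants: 12 (1R,4aS,7aS)-7-(hydroxymethyl)-1-[(4-methoxybenzyl)oxy]-1,4a,5,7a-tetrahydrocyclopenta[c]pyran-4-yl trifluoromethanesulfonate
Product: 13 7α,8α-epoxide of 12 (oxirane oxygen on the α face, cis to C1 and C4; C10–OH free)
Conditions: Ti(OiPr)4 (1.0 equiv), D-(−)-diisopropyl tartrate (1.2 equiv), t-BuOOH (2 equiv), 4 Å molecular sieves, CH2Cl2, −20 °C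
Reagents that add atoms: tert-butyl hydroperoxide, CC(C)(C)OO
Why: Sharpless asymmetric epoxidation, in which the D-(−)-tartrate complex should deliver the peroxide oxygen to the α face of the C7=C8 allylic alcohol (reagent control against the modest preference for the convex β face), setting C7 and the C8–O bond.

Step 9
Reactants: 14 tert-butyl(4-ethynylphenoxy)dimethylsilane
Product: 16 3-[4-(tert-butyldimethylsilyloxy)phenyl]prop-2-ynoic acid, via lithium acetylide 15 (not isolated)
Conditions: n-BuLi (1.05 equiv), THF, −78 °C; CO2 (g), −78 → 0 °C; then 1 M HCl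
Reagents that add atoms: carbon dioxide, O=C=O
Why: Deprotonation of the terminal alkyne and carboxylation of the acetylide give the arylpropiolic acid.

Step 10
Reactants: 16 3-[4-(tert-butyldimethylsilyloxy)phenyl]prop-2-ynoic acid
Product: 17 (2Z)-3-[4-(tert-butyldimethylsilyloxy)phenyl]prop-2-enoic acid
Conditions: H2 (1 atm), Pd/CaCO3 poisoned with Pb(OAc)2, quinoline, EtOAc, rt, dark
Reagents that add atoms: none
Why: Lindlar semihydrogenation, in which syn delivery of hydrogen on the poisoned palladium surface gives the Z-alkene and stops before over-reduction.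

Step 11
Reactants: 13 7α,8α-epoxide of 12; 17 (2Z)-3-[4-(tert-butyldimethylsilyloxy)phenyl]prop-2-enoic acid
Product: 18 (1R,4aS,6S,7R,7aS)-7-hydroxy-7-(hydroxymethyl)-1-[(4-methoxybenzyl)oxy]-4-{[(trifluoromethyl)sulfonyl]oxy}-1,4a,5,6,7,7a-hexahydrocyclopenta[c]pyran-6-yl (2Z)-3-[4-(tert-butyldimethylsilyloxy)phenyl]prop-2-enoate
Conditions: Ti(OiPr)4 (1.5 equiv), 17 (1.5 equiv), CH2Cl2, rt, dark
Reagents that add atoms: none
Why: Titanium-mediated regioselective opening of a 2,3-epoxy alcohol by a carboxylic acid, in which the carboxylate attacks the distal secondary carbon C7 of the alkoxide–epoxide chelate from the β face with inversion, giving the 7β-ester trans to the retained 8α-hydroxyl.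

Step 12
Reactants: 18 the 7β-coumarate diol
Product: 19 (1R,4aS,6S,7R,7aS)-7-{[(tert-butyldimethylsilyl)oxy]methyl}-7-hydroxy-1-[(4-methoxybenzyl)oxy]-4-{[(trifluoromethyl)sulfonyl]oxy}-1,4a,5,6,7,7a-hexahydrocyclopenta[c]pyran-6-yl (2Z)-3-[4-(tert-butyldimethylsilyloxy)phenyl]prop-2-enoate
Conditions: t-BuMe2SiCl (1.2 equiv), imidazole (2.5 equiv), CH2Cl2, 0 °C
Reagents that add atoms: tert-butyldimethylsilyl chloride, CC(C)(C)[Si](C)(C)Cl
Why: Silylation of the primary C10 hydroxyl is much faster than that of the tertiary C8 hydroxyl, so only C10–OH is masked before the acetal exchange.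

Step 13
Reactants: 19 the C10 silyl ether
Product: 20 (1R,4aS,6S,7R,7aS)-7-{[(tert-butyldimethylsilyl)oxy]methyl}-1,7-dihydroxy-4-{[(trifluoromethyl)sulfonyl]oxy}-1,4a,5,6,7,7a-hexahydrocyclopenta[c]pyran-6-yl (2Z)-3-[4-(tert-butyldimethylsilyloxy)phenyl]prop-2-enoate (C1 lactol)
Conditions: DDQ (1.5 equiv), CH2Cl2–pH 7 phosphate buffer (10:1), 0 °C → rt, dark
Reagents that add atoms: none
Why: Oxidative cleavage of the 4-methoxybenzyl acetal (benzylic hydride abstraction by the quinone, then hydrolysis of the oxocarbenium ion) frees the lactol without breaking the C1–O bond, so C1 keeps its configuration, and the electron-poor enol triflate is not attacked.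

Step 14
Reactants: 20 the C1 lactol; 21 (R)-3-methylpentanoic acid
Product: 22 (1S,4aS,6S,7R,7aS)-7-{[(tert-butyldimethylsilyl)oxy]methyl}-6-{[(2Z)-3-[4-(tert-butyldimethylsilyloxy)phenyl]prop-2-enoyl]oxy}-7-hydroxy-4-{[(trifluoromethyl)sulfonyl]oxy}-1,4a,5,6,7,7a-hexahydrocyclopenta[c]pyran-1-yl (3R)-3-methylpentanoate
Conditions: DCC (1.3 equiv), DMAP (0.2 equiv), 21 (1.2 equiv), CH2Cl2, 0 °C, dark
Reagents that add atoms: none
Why: Steglich esterification acylates the lactol oxygen with retention at C1 (the 1β-acyloxy acetal anti to the cyclopentane is also the favoured anomer), while the tertiary C8 hydroxyl does not react.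

Step 15
Reactants: 22 the C1 ester vinyl triflate
Product: 23 (1S,4aS,6S,7R,7aS)-7-{[(tert-butyldimethylsilyl)oxy]methyl}-6-{[(2Z)-3-[4-(tert-butyldimethylsilyloxy)phenyl]prop-2-enoyl]oxy}-7-hydroxy-4-(hydroxymethyl)-1,4a,5,6,7,7a-hexahydrocyclopenta[c]pyran-1-yl (3R)-3-methylpentanoate
Conditions: Bu3SnCH2OH (1.5 equiv), Pd(PPh3)4 (10 mol %), LiCl (3 equiv), 1,4-dioxane, 80 °C, dark
Reagents that add atoms: (tributylstannyl)methanol, CCCC[Sn](CCCC)(CCCC)CO
Why: Stille coupling of the vinyl triflate with the hydroxymethylstannane (oxidative addition, chloride-assisted transmetalation, reductive elimination) installs C11 directly at the alcohol oxidation level under neutral conditions that the esters tolerate.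

Step 16
Reactants: 23 the bis-silyl ether
Product: 24 (1S,4aS,6S,7R,7aS)-7-hydroxy-4,7-bis(hydroxymethyl)-6-{[(2Z)-3-(4-hydroxyphenyl)prop-2-enoyl]oxy}-1,4a,5,6,7,7a-hexahydrocyclopenta[c]pyran-1-yl (3R)-3-methylpentanoate (CNP0217341.1)
Conditions: HF·pyridine, pyridine, THF, 0 °C → rt, dark
Reagents that add atoms: none
Why: Fluoride-mediated cleavage of the aryl and primary silyl ethers under buffered, weakly acidic conditions should leave the acyloxy acetal, the enol ether and the Z-enoate intact.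

Compound list
1 | furfuryl alcohol | OCc1ccco1 | starting material
2 | 6-hydroxy-2H-pyran-3(6H)-one (racemic, C1 labile) | OC1OCC(=O)C=C1 | intermediate
3 | (S)-6-(isobutyryloxy)-2H-pyran-3(6H)-one | CC(C)C(=O)O[C@@H]1OCC(=O)C=C1 | intermediate
4 | (R)-6-[(4-methoxybenzyl)oxy]-2H-pyran-3(6H)-one | COc1ccc(CO[C@@H]2OCC(=O)C=C2)cc1 | intermediate
5 | methyl (Z)-2-bromobut-2-enoate | C/C=C(\Br)C(=O)OC | starting material
6 | lithium 2-bromo-1-methoxybuta-1,3-dien-1-olate (not isolated) | C=CC(Br)=C([O-])OC.[Li+] | intermediate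
7 | lithium enolate of the Michael adduct at C9, trans to the C1 alkoxy group, C8 epimers (not isolated) | COc1ccc(CO[C@@H]2OCC([O-])=C[C@H]2C(Br)(C=C)C(=O)OC)cc1.[Li+] | intermediate
8 | methyl (1S,2R,6R)-2-[(4-methoxybenzyl)oxy]-5-oxo-7-vinyl-3-oxabicyclo[4.1.0]heptane-7-carboxylate (C8 unspecified, both epimers) | COc1ccc(CO[C@@H]2OCC(=O)[C@H]3C(C=C)(C(=O)OC)[C@@H]23)cc1 | intermediate
9 | methyl (1R,4aS,7aS)-1-[(4-methoxybenzyl)oxy]-4-oxo-1,3,4,4a,5,7a-hexahydrocyclopenta[c]pyran-7-carboxylate | COc1ccc(CO[C@@H]2OCC(=O)[C@H]3CC=C(C(=O)OC)[C@@H]23)cc1 | intermediate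
10 | potassium C3=C4 enolate of 9 (not isolated) | COc1ccc(CO[C@@H]2OC=C([O-])[C@H]3CC=C(C(=O)OC)[C@@H]23)cc1.[K+] | intermediate
11 | methyl (1R,4aS,7aS)-1-[(4-methoxybenzyl)oxy]-4-{[(trifluoromethyl)sulfonyl]oxy}-1,4a,5,7a-tetrahydrocyclopenta[c]pyran-7-carboxylate | COc1ccc(CO[C@@H]2OC=C(OS(=O)(=O)C(F)(F)F)[C@H]3CC=C(C(=O)OC)[C@@H]23)cc1 | intermediate
12 | (1R,4aS,7aS)-7-(hydroxymethyl)-1-[(4-methoxybenzyl)oxy]-1,4a,5,7a-tetrahydrocyclopenta[c]pyran-4-yl trifluoromethanesulfonate | COc1ccc(CO[C@@H]2OC=C(OS(=O)(=O)C(F)(F)F)[C@H]3CC=C(CO)[C@@H]23)cc1 | intermediate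
13 | 7α,8α-epoxide of 12 (epoxy alcohol) | COc1ccc(CO[C@@H]2OC=C(OS(=O)(=O)C(F)(F)F)[C@H]3C[C@H]4O[C@@]4(CO)[C@@H]23)cc1 | intermediate
14 | tert-butyl(4-ethynylphenoxy)dimethylsilane | C#Cc1ccc(O[Si](C)(C)C(C)(C)C)cc1 | starting material
15 | lithium acetylide of 14 (not isolated) | [Li]C#Cc1ccc(O[Si](C)(C)C(C)(C)C)cc1 | intermediate
16 | 3-[4-(tert-butyldimethylsilyloxy)phenyl]prop-2-ynoic acid | OC(=O)C#Cc1ccc(O[Si](C)(C)C(C)(C)C)cc1 | intermediate
17 | (2Z)-3-[4-(tert-butyldimethylsilyloxy)phenyl]prop-2-enoic acid | OC(=O)/C=C\c1ccc(O[Si](C)(C)C(C)(C)C)cc1 | intermediate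
18 | 7β-(Z)-coumarate, 8α-OH, C10–OH, C1–O-(4-methoxybenzyl), C4 triflate (1R,4aS,6S,7R,7aS) | COc1ccc(CO[C@@H]2OC=C(OS(=O)(=O)C(F)(F)F)[C@H]3C[C@H](OC(=O)/C=C\c4ccc(O[Si](C)(C)C(C)(C)C)cc4)[C@](O)(CO)[C@@H]23)cc1 | intermediate
19 | C10 tert-butyldimethylsilyl ether of 18 | COc1ccc(CO[C@@H]2OC=C(OS(=O)(=O)C(F)(F)F)[C@H]3C[C@H](OC(=O)/C=C\c4ccc(O[Si](C)(C)C(C)(C)C)cc4)[C@](O)(CO[Si](C)(C)C(C)(C)C)[C@@H]23)cc1 | intermediate
20 | C1 lactol (1R,4aS,6S,7R,7aS) | O[C@@H]1OC=C(OS(=O)(=O)C(F)(F)F)[C@H]2C[C@H](OC(=O)/C=C\c3ccc(O[Si](C)(C)C(C)(C)C)cc3)[C@](O)(CO[Si](C)(C)C(C)(C)C)[C@@H]12 | intermediate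
21 | (R)-3-methylpentanoic acid | CC[C@@H](C)CC(=O)O | starting material
22 | C1 (3R)-3-methylpentanoate, C4 triflate (1S,4aS,6S,7R,7aS) | CC[C@@H](C)CC(=O)O[C@@H]1OC=C(OS(=O)(=O)C(F)(F)F)[C@H]2C[C@H](OC(=O)/C=C\c3ccc(O[Si](C)(C)C(C)(C)C)cc3)[C@](O)(CO[Si](C)(C)C(C)(C)C)[C@@H]12 | intermediate
23 | bis-silyl ether of the target (C11–OH free) | CC[C@@H](C)CC(=O)O[C@@H]1OC=C(CO)[C@H]2C[C@H](OC(=O)/C=C\c3ccc(O[Si](C)(C)C(C)(C)C)cc3)[C@](O)(CO[Si](C)(C)C(C)(C)C)[C@@H]12 | intermediate
24 | CNP0217341.1 | CC[C@@H](C)CC(=O)O[C@@H]1OC=C(CO)[C@H]2C[C@H](OC(=O)/C=C\c3ccc(O)cc3)[C@](O)(CO)[C@@H]12 | target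

Total step count: 16. Longest linear sequence: 14 steps (steps 1–8 and 11–16, from furfuryl alcohol); steps 9–10 prepare acid 17.

Steps most likely to fail

Step 5 (key step). The pyrolysis may be eroded by the homodienyl 1,5-hydrogen shift of the endo-vinyl epimer or by thermal loss of 4-methoxybenzyl alcohol from the acetal. The fallback runs the ring expansion as an ionic, stepwise process from 8. MgI2 (1.2 equiv) in THF at 60 °C should open the ketone-activated C5–C8 bond by SN2′ attack of iodide at the vinyl terminus C6. This gives the iodomagnesium enolate of the (E)-allylic iodide F1, which should close by intramolecular C-alkylation of C5 on C6 (5-exo-tet) and return to the route at 9. Re-closure to the cyclopropane is reversible, so the cyclopentene is the sink.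

Step 8. The epoxidation is the mismatched pairing, so poor facial selectivity or a sluggish reaction on the concave α face is possible. The fallback reaches the same epoxide by substrate control from 12. NBS in THF–H2O at 0 °C should form the bromonium ion on the convex β face and water should open it trans, giving the bromohydrin F2 (7β-Br, 8α-OH). K2CO3 in MeOH at 0 °C should then close the α-oxide with inversion at C7 and return to the route at 13. Either regiochemistry of water attack leads to the same α-epoxide.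

Step 15. Transmetalation of the oxygen-substituted vinyl triflate may be slow, so protodetriflation or Z-to-E isomerisation of the coumarate during prolonged heating could take over. The fallback introduces C11 in two milder steps from 22. Palladium-catalysed formylation (Pd(OAc)2, 1,3-bis(diphenylphosphino)propane, CO 1 atm, Et3SiH, Et3N, DMF, 60 °C) should give the vinylogous formate aldehyde F3. Luche reduction (NaBH4, CeCl3·7H2O, MeOH, −40 °C) should then reduce only the aldehyde and return to the route at 23.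

Further compounds
F1 | step 5 | iodomagnesium enolate of methyl (E)-4-iodo-2-[(2R,3S)-2-(4-methoxybenzyloxy)-5-oxo-tetrahydropyran-3-yl]but-2-enoate (C6 cis to C9) | COc1ccc(CO[C@@H]2OCC(O[Mg]I)=C[C@H]2/C(C(=O)OC)=C\CI)cc1
F2 | step 8 | 7β-bromo-8α-hydroxy bromohydrin of 12 (C10–OH free) | COc1ccc(CO[C@@H]2OC=C(OS(=O)(=O)C(F)(F)F)[C@H]3C[C@H](Br)[C@](O)(CO)[C@@H]23)cc1
F3 | step 15 | C4-formyl analogue of 23 (C11 aldehyde) | CC[C@@H](C)CC(=O)O[C@@H]1OC=C(C=O)[C@H]2C[C@H](OC(=O)/C=C\c3ccc(O[Si](C)(C)C(C)(C)C)cc3)[C@](O)(CO[Si](C)(C)C(C)(C)C)[C@@H]12
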